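(The readings are simulated for substances that don't exist; scatter was added.)

The trap at this bench was to read a bent curve as a flask at rest, so I left my successor a clock instead of a plateau.

| flask | X | E | temperature | remark | time |
|---|---|---|---|---|---|
| Monday's | 0.50 M | 0.28 M | 20 °C | run made earlier |  |
| Friday's | 0.50 M | 0.90 M | 35 °C | run made earlier |  |
| winter | 0.50 M | 0.490 M | 45 °C |  | 20 h |
| midnight | 0.50 M | 0.490 M | 25 °C |  | 20 h |
| spring | 0.50 M | 1.50 M | 25 °C |  | 20 h |
| autumn | 0.50 M | 1.50 M | 45 °C |  | 20 h |

- Monday's (time / h: Q / %): 0.833: 4; 1.50: 2; 3.00: 4; 5.00: 6; 10.0: 9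
- Friday's (time / h: Q / %): 1.33: 31; 2.50: 41; 4.00: 46; 5.00: 52; 6.00: 56

(scatter of a reading: 2 percentage points)

- all flasks from highest to lowest amount of Q, in percent of the X charged, at 20 h (winter / midnight / spring / autumn)
- the same order at 2.0 h (winter / midnight / spring / autumn)
- the amount of Q, in percent of the X charged of the flask you put first, at 20 h
- the amount of Q, in percent of the X charged of the flask you put last, at 20 h

- the earlier runs were read with a standard deviation of 2 percentage points

Each flask held X and E making Q. I took the rate constant of X + E → Q from one reading per run, Monday's last and Friday's first, each with its scatter of 2 points: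

k(Monday) = 0.0337 /M/h, k(Friday) = 0.310 /M/h

I carried ln k straight through temperature, which gave 0.0706 /M/h at 25 °C and 1.36 /M/h at 45 °C. My clock is the time in which X would fall to half through that step with [E] held at its charge, a pseudo-first-order half-life, ln(2)/(k[E]). For midnight it came to 20.0 h, for spring 6.55 h, for winter 1.04 h and for autumn, at its own 45 °C, 0.339 h.

Friday's clock was 2.48 h, so at 6.00 h it allowed 81.3% of Q, but I read 56%. I joined the two ends by scaling the climb to that run's ceiling:

ceiling = 68.9%; Q at a given time = ceiling × share of X gone by that time on the clock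

Borrowing that ceiling was my weakest step, since Friday's charge differed. It gave 60.6% for spring and 34.4% for midnight at 20 h. Winter and autumn would stand on the far end by then, because their clocks are short, and their heights I could not reckon. My note said not to touch the baths, because at one charge winter's clock runs shorter than midnight's.

The forecast gave spring > autumn > midnight > winter at 20 h and autumn > winter > spring > midnight at 2.0 h, with 78% first and 28% last, above my spring, reasoning that “the reaction is reversible”.

The flasks gave spring > autumn > winter > midnight and autumn > winter > spring > midnight, with 67.1% and 32.4%.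

    X + E → Q (k = 0.130 /M/h, Ea = 81.0 kJ/mol)
    X + E → G, rate k2*[X] as long as [E] is above zero (k = 8.50 × 10⁻⁴ /h, Ea = 99.0 kJ/mol)
    X + Q → J (k = 0.140 /M/h, Ea = 62.0 kJ/mol)
    Q ⇌ L (K = 0.400, k = 0.00280 /h, Ea = 102 kJ/mol, ΔH = −13.0 kJ/mol)
    (constants at 25 °C)

Spring held 67.1% of Q against my 60.6%, and midnight 32.4% against my 34.4%. With a clock of 20.0 h, midnight kept 30% of its X at 20.0 h. A repeat of midnight at 50 °C, clock 0.496 h, kept 0.019%. Spring had not come to rest: by 200 h its Q fell to 53.8% while L rose from 2.90% to 17.3%. Autumn's Q stood at 62.2% at 20.0 h and 61.5% at 200 h. Left ten times as long, midnight's X reached 0.0167% and its Q 26.4%.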